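**Strategy.** The 22-membered ring (ring A C3–C5, the ether oxygen, ring B C1′–C4′, the carbinol carbon and the C13 tether) is closed last at its only stereogenic olefin, the Z-CH=CH that lies six CH2 groups from the carbinol carbon and five from ring A. Because this alkene is isolated, unhindered and flanked only by CH2 groups, a kinetically Z-selective ring-closing metathesis of two terminal vinyl groups closes the macrocycle and fixes the alkene geometry in one operation. The precursor is an open diaryl ether: ring A carries a hept-6-enyl chain, ring B an (R)-1-hydroxynon-8-enyl chain, and the three phenols are TBS ethers. It is assembled by O-arylation, Negishi coupling and catalytic asymmetric aldehyde alkylation.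

Key step: step 6

Assumption: compounds 2, 6 and 9 and the cyclometalated ruthenium catalyst are taken as purchasable. Ring A is numbered C1 (OH), C3 (chain), C5 (ether O); ring B is numbered C1′ (ether O), C2′/C6′ (OH), C4′ (carbinol carbon). TBS = tert-butyldimethylsilyl.

Step 1
Reactants: 1 syringaldehyde (4-hydroxy-3,5-dimethoxybenzaldehyde); 2 (3-bromo-5-methoxyphenyl)boronic acid
Product: 3 4-(3-bromo-5-methoxyphenoxy)-3,5-dimethoxybenzaldehyde
Conditions: Cu(OAc)2 (2 equiv), pyridine (5 equiv), 4 Å MS, CH2Cl2, dry air, rt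
Reagents that add atoms: none
Why: Chan–Lam–Evans O-arylation, in which the aryl group passes from boron to divalent copper, the phenoxide binds and C–O reductive elimination from trivalent copper occurs at room temperature, conditions that accept di-ortho-substituted electron-poor phenols and leave the aldehyde and the aryl bromide untouched.

Step 2
Reactants: 3 4-(3-bromo-5-methoxyphenoxy)-3,5-dimethoxybenzaldehyde
Product: 4 4-(3-bromo-5-hydroxyphenoxy)-3,5-dihydroxybenzaldehyde
Conditions: BBr3 (6 equiv), CH2Cl2, −78 °C to rt; then H2O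
Reagents that add atoms: none
Why: Lewis acid-mediated aryl methyl ether cleavage (O–B coordination, then SN2 attack of bromide on each methyl group), carried out before any alkene or benzylic alcohol is present; the diaryl ether and aryl bromide are inert and the aldehyde is restored on aqueous work-up.

Step 3
Reactants: 4 4-(3-bromo-5-hydroxyphenoxy)-3,5-dihydroxybenzaldehyde
Product: 5 4-[3-bromo-5-(tert-butyldimethylsilyloxy)phenoxy]-3,5-bis(tert-butyldimethylsilyloxy)benzaldehyde
Conditions: TBSCl (3.6 equiv), imidazole, DMF, rt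
Reagents that add atoms: tert-butyldimethylsilyl chloride, CC(C)(C)[Si](C)(C)Cl
Why: Imidazole-promoted O-silylation of all three phenols gives ethers that survive the organozinc, organotitanium and metathesis steps and are removed at the end by fluoride without acid.

Step 4
Reactants: 5 4-[3-bromo-5-(tert-butyldimethylsilyloxy)phenoxy]-3,5-bis(tert-butyldimethylsilyloxy)benzaldehyde; 6 7-bromohept-1-ene
Product: 8 4-[3-(hept-6-en-1-yl)-5-(tert-butyldimethylsilyloxy)phenoxy]-3,5-bis(tert-butyldimethylsilyloxy)benzaldehyde, via hept-6-en-1-ylzinc bromide 7 (not isolated)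
Conditions: 6, Zn dust, I2 (5 mol%), DMA, 70 °C; then 5, Pd(OAc)2 (2 mol%), 2-dicyclohexylphosphino-2′,6′-dimethoxybiphenyl (SPhos, 4 mol%), THF, rt
Reagents that add atoms: none
Why: Negishi sp3–sp2 cross-coupling (oxidative addition of zerovalent palladium into the aryl C–Br bond, transmetalation from the primary alkylzinc bromide, reductive elimination faster than β-hydride elimination with the bulky biarylphosphine); alkylzinc halides do not add to the aromatic aldehyde or attack the silyl ethers under these conditions.

Step 5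
Reactants: 8 4-[3-(hept-6-en-1-yl)-5-(tert-butyldimethylsilyloxy)phenoxy]-3,5-bis(tert-butyldimethylsilyloxy)benzaldehyde; 9 8-bromooct-1-ene
Product: 12 (R)-1-{4-[3-(hept-6-en-1-yl)-5-(tert-butyldimethylsilyloxy)phenoxy]-3,5-bis(tert-butyldimethylsilyloxy)phenyl}non-8-en-1-ol, via oct-7-en-1-ylmagnesium bromide 10 (not isolated), via oct-7-en-1-yltitanium triisopropoxide 11 (not isolated)
Conditions: 9, Mg, Et2O, rt; Ti(OiPr)4, CH2Cl2, −78 °C; slow addition to 8, (R)-3-(3,5-diphenylphenyl)-5,5′,6,6′,7,7′,8,8′-octahydro-1,1′-bi-2-naphthol (3 mol%), Ti(OiPr)4, CH2Cl2, 0 °C; aq. NH4Cl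
Reagents that add atoms: none
Why: Catalytic enantioselective 1,2-addition of a Grignard-derived alkyltitanium triisopropoxide to an aromatic aldehyde under a titanium H8-BINOLate catalyst, in which the (R)-ligand complex activates the aldehyde and is expected to direct alkyl transfer to its Re face to give the (R)-carbinol (its antipode would be used should the sense prove opposite), while slow addition keeps the uncatalysed racemic pathway small.

Step 6
Reactants: 12 (R)-1-{4-[3-(hept-6-en-1-yl)-5-(tert-butyldimethylsilyloxy)phenoxy]-3,5-bis(tert-butyldimethylsilyloxy)phenyl}non-8-en-1-ol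
Product: 13 tris(tert-butyldimethylsilyl) ether of the target at the three phenolic oxygens, the (R,Z)-configured 22-membered diaryl ether macrocycle with free carbinol OH
Conditions: Ru(κ2-O2NO)(=CH-C6H4-2-OiPr)[C,C-chelating 1-(adamantan-1-yl)-3-(2,6-diisopropylphenyl)imidazolidin-2-ylidene] (7.5 mol%), ClCH2CH2Cl (3 mM), 60 °C, static vacuum
Reagents that add atoms: none
Why: The ruthenium alkylidene takes up one terminal vinyl group, the resulting substrate-bound alkylidene undergoes intramolecular [2+2] cycloaddition with the second vinyl group to a ruthenacyclobutane, and cycloreversion releases the macrocycle and a ruthenium methylidene that leaves as ethene. The closest known reaction type is Z-selective macrocyclic ring-closing metathesis of α,ω-dienes with cyclometalated ruthenium carbene catalysts, established for large lactones, lactams and ketones. The 22-membered ring is closed by head-to-head union of the two terminal CH2=CH groups, a strain-free, entropy-limited macrocyclisation run at 3 mM. The only new stereoelement, the C=C geometry, is catalyst-controlled: in the side-bound metallacycle the N-aryl group of the chelated carbene lies over the ring and forces both substituents to the opposite face, so cycloreversion should give the Z-alkene; the carbinol centre is not involved. The step needs ring closure over oligomerisation and kinetic Z over E selectivity, and the substrate secures both because its only alkenes are two unhindered monosubstituted vinyl groups, each at least five CH2 groups from an arene or heteroatom, while ethene is removed under static vacuum so that the Z-product is not reopened by ethenolysis. The free secondary alcohol and the aryl silyl ethers are tolerated by this catalyst class, and any minor E isomer should be separable on AgNO3-impregnated silica.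

Step 7
Reactants: 13 tris(tert-butyldimethylsilyl) ether of the target
Product: 14 target, the (R,Z)-configured 22-membered diaryl ether macrocycle with three free phenols and the (R)-carbinol
Conditions: Bu4NF (3.5 equiv), AcOH (3.5 equiv), THF, 0 °C to rt
Reagents that add atoms: none
Why: Fluoride-mediated cleavage of aryl silyl ethers (Si–F bond formation), buffered with acetic acid so that the phenols are not held as air-sensitive phenoxides; the benzylic alcohol, its configuration and the Z-alkene are not touched.

**Compound list**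

1 | syringaldehyde (4-hydroxy-3,5-dimethoxybenzaldehyde) | O=Cc1cc(OC)c(O)c(OC)c1 | starting material
2 | (3-bromo-5-methoxyphenyl)boronic acid | COc1cc(Br)cc(B(O)O)c1 | starting material
3 | 4-(3-bromo-5-methoxyphenoxy)-3,5-dimethoxybenzaldehyde | COc1cc(Br)cc(Oc2c(OC)cc(C=O)cc2OC)c1 | intermediate
4 | 4-(3-bromo-5-hydroxyphenoxy)-3,5-dihydroxybenzaldehyde | Oc1cc(Br)cc(Oc2c(O)cc(C=O)cc2O)c1 | intermediate
5 | 4-[3-bromo-5-(tert-butyldimethylsilyloxy)phenoxy]-3,5-bis(tert-butyldimethylsilyloxy)benzaldehyde | CC(C)(C)[Si](C)(C)Oc1cc(Br)cc(Oc2c(O[Si](C)(C)C(C)(C)C)cc(C=O)cc2O[Si](C)(C)C(C)(C)C)c1 | intermediate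
6 | 7-bromohept-1-ene | C=CCCCCCBr | starting material
7 | hept-6-en-1-ylzinc bromide | C=CCCCCC[Zn]Br | intermediate (not isolated)
8 | 4-[3-(hept-6-en-1-yl)-5-(tert-butyldimethylsilyloxy)phenoxy]-3,5-bis(tert-butyldimethylsilyloxy)benzaldehyde | CC(C)(C)[Si](C)(C)Oc1cc(CCCCCC=C)cc(Oc2c(O[Si](C)(C)C(C)(C)C)cc(C=O)cc2O[Si](C)(C)C(C)(C)C)c1 | intermediate
9 | 8-bromooct-1-ene | C=CCCCCCCBr | starting material
10 | oct-7-en-1-ylmagnesium bromide | C=CCCCCCC[Mg]Br | intermediate (not isolated)
11 | oct-7-en-1-yltitanium triisopropoxide | C=CCCCCCC[Ti](OC(C)C)(OC(C)C)OC(C)C | intermediate (not isolated)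
12 | (R)-1-{4-[3-(hept-6-en-1-yl)-5-(tert-butyldimethylsilyloxy)phenoxy]-3,5-bis(tert-butyldimethylsilyloxy)phenyl}non-8-en-1-ol | CC(C)(C)[Si](C)(C)Oc1cc(CCCCCC=C)cc(Oc2c(O[Si](C)(C)C(C)(C)C)cc([C@H](O)CCCCCCC=C)cc2O[Si](C)(C)C(C)(C)C)c1 | intermediate
13 | tris(tert-butyldimethylsilyl) ether of the target, (R,Z)-macrocycle | CC(C)(C)[Si](C)(C)Oc1cc2cc(c1)Oc1c(O[Si](C)(C)C(C)(C)C)cc(cc1O[Si](C)(C)C(C)(C)C)[C@H](O)CCCCCC/C=C\CCCCC2 | intermediate
14 | target, (R,Z)-configured 22-membered diaryl ether macrocycle | Oc1cc2cc(c1)Oc1c(O)cc(cc1O)[C@H](O)CCCCCC/C=C\CCCCC2 | target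

**Step count and risks**

Total step count: 7. Longest linear sequence: 7 steps (1 → 3 → 4 → 5 → 8 → 12 → 13 → 14).

Steps most likely to fail:

Step 6. Kinetic Z-selectivity may be eroded by secondary metathesis of the product, and ring closure may lose to oligomerisation or catalyst decay. The fallback replaces olefin metathesis by alkyne metathesis followed by semi-hydrogenation; it sets out from 5 and comes back to the route at 14. Negishi coupling of 5 with oct-6-yn-1-ylzinc bromide F1 (from 8-bromooct-2-yne, Zn, DMA; Pd(OAc)2, SPhos) would give 4-[3-(oct-6-yn-1-yl)-5-(tert-butyldimethylsilyloxy)phenoxy]-3,5-bis(tert-butyldimethylsilyloxy)benzaldehyde F2. The titanium H8-BINOLate alkylation of step 5, now with non-7-yn-1-ylmagnesium bromide F3 (from 9-bromonon-2-yne) through non-7-yn-1-yltitanium triisopropoxide F4, would give the (R)-diyne alcohol F5. Silylation (TBSOTf, 2,6-lutidine, CH2Cl2) would give the tetrasilyl diyne F6. Ring-closing alkyne metathesis with Mo(≡C-C6H4-4-OMe)(OSiPh3)3 (toluene, 5 Å MS, 80 °C), which has no E/Z issue, would give the 22-membered tetrasilyl cycloalkyne F7 with loss of but-2-yne. Lindlar semi-hydrogenation (H2, Pd/CaCO3 poisoned with Pb(OAc)2, quinoline, EtOAc) would give the tetrasilyl (Z)-cycloalkene F8 by syn addition of hydrogen, and Bu4NF in THF would give 14.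

Step 5. Facial discrimination may be incomplete because uncatalysed addition of residual alkylmagnesium or alkyltitanium competes with the ligand-accelerated pathway. The fallback sets the stereocentre by ketone reduction instead of carbonyl alkylation; it sets out from 8 and comes back at 12. Plain addition of 10 to 8 (THF, −78 °C) would give the racemic 1-aryl-non-8-en-1-ol F9. Dess–Martin periodinane (NaHCO3, CH2Cl2) would give the aryl ketone, 1-aryl-non-8-en-1-one F10. Noyori asymmetric transfer hydrogenation with RuCl[(R,R)-TsDPEN](p-cymene) in HCO2H/Et3N at rt delivers hydride by an outer-sphere pathway with CH/π recognition of the arene and leaves terminal alkenes and aryl silyl ethers alone; it would give (R)-12.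

Step 1. C–O bond formation may be slow with the hindered, electron-poor phenoxide, so that protodeboronation and oxidative homocoupling consume the boronic acid. The fallback is a metal-free arylation with a diaryliodonium salt; it sets out from 1 and comes back at 3. One-pot oxidation of 1-bromo-3-iodo-5-methoxybenzene (mCPBA, TsOH·H2O, MeCN) and trapping with 1,3,5-trimethoxybenzene would give (3-bromo-5-methoxyphenyl)(2,4,6-trimethoxyphenyl)iodonium tosylate F11. The potassium phenoxide of 1 (KOtBu, THF, rt) would be arylated by ligand coupling at trivalent iodine, which is little affected by ortho substituents on the phenoxide and transfers the less electron-rich aryl group, to give 3.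

**Further compounds**

F1 | step 6 | oct-6-yn-1-ylzinc bromide | CC#CCCCCC[Zn]Br
F2 | step 6 | 4-[3-(oct-6-yn-1-yl)-5-(tert-butyldimethylsilyloxy)phenoxy]-3,5-bis(tert-butyldimethylsilyloxy)benzaldehyde | CC(C)(C)[Si](C)(C)Oc1cc(CCCCCC#CC)cc(Oc2c(O[Si](C)(C)C(C)(C)C)cc(C=O)cc2O[Si](C)(C)C(C)(C)C)c1
F3 | step 6 | non-7-yn-1-ylmagnesium bromide | CC#CCCCCCC[Mg]Br
F4 | step 6 | non-7-yn-1-yltitanium triisopropoxide | CC#CCCCCCC[Ti](OC(C)C)(OC(C)C)OC(C)C
F5 | step 6 | (R)-1-{4-[3-(oct-6-yn-1-yl)-5-(tert-butyldimethylsilyloxy)phenoxy]-3,5-bis(tert-butyldimethylsilyloxy)phenyl}dec-8-yn-1-ol | CC(C)(C)[Si](C)(C)Oc1cc(CCCCCC#CC)cc(Oc2c(O[Si](C)(C)C(C)(C)C)cc([C@H](O)CCCCCCC#CC)cc2O[Si](C)(C)C(C)(C)C)c1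
F6 | step 6 | tert-butyldimethylsilyl ether of F5 at the carbinol oxygen (tetrasilyl diyne) | CC(C)(C)[Si](C)(C)Oc1cc(CCCCCC#CC)cc(Oc2c(O[Si](C)(C)C(C)(C)C)cc([C@H](O[Si](C)(C)C(C)(C)C)CCCCCCC#CC)cc2O[Si](C)(C)C(C)(C)C)c1
F7 | step 6 | tetrasilyl (R)-configured 22-membered cycloalkyne | CC(C)(C)[Si](C)(C)Oc1cc2cc(c1)Oc1c(O[Si](C)(C)C(C)(C)C)cc(cc1O[Si](C)(C)C(C)(C)C)[C@H](O[Si](C)(C)C(C)(C)C)CCCCCCC#CCCCCC2
F8 | step 6 | tetrakis(tert-butyldimethylsilyl) ether of the target, (R,Z)-macrocycle | CC(C)(C)[Si](C)(C)Oc1cc2cc(c1)Oc1c(O[Si](C)(C)C(C)(C)C)cc(cc1O[Si](C)(C)C(C)(C)C)[C@H](O[Si](C)(C)C(C)(C)C)CCCCCC/C=C\CCCCC2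
F9 | step 5 | racemic 1-{4-[3-(hept-6-en-1-yl)-5-(tert-butyldimethylsilyloxy)phenoxy]-3,5-bis(tert-butyldimethylsilyloxy)phenyl}non-8-en-1-ol | CC(C)(C)[Si](C)(C)Oc1cc(CCCCCC=C)cc(Oc2c(O[Si](C)(C)C(C)(C)C)cc(C(O)CCCCCCC=C)cc2O[Si](C)(C)C(C)(C)C)c1
F10 | step 5 | 1-{4-[3-(hept-6-en-1-yl)-5-(tert-butyldimethylsilyloxy)phenoxy]-3,5-bis(tert-butyldimethylsilyloxy)phenyl}non-8-en-1-one | CC(C)(C)[Si](C)(C)Oc1cc(CCCCCC=C)cc(Oc2c(O[Si](C)(C)C(C)(C)C)cc(C(=O)CCCCCCC=C)cc2O[Si](C)(C)C(C)(C)C)c1
F11 | step 1 | (3-bromo-5-methoxyphenyl)(2,4,6-trimethoxyphenyl)iodonium tosylate | COc1cc(Br)cc([I+]c2c(OC)cc(OC)cc2OC)c1.Cc1ccc(S(=O)(=O)[O-])cc1
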